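My reckoning began from a unit, the reciprocal molarity, which is the unit of the constant I carried through this flask.

Z 1.0 M; Q 0.600 M; time 20 min

    Z.Q ⇌ X + L (K1 = 0.34 M, k1 = 0.020 s⁻¹)
    Z + Q ⇌ Z.Q (K2 = 0.72 M⁻¹, k2 = 0.059 M⁻¹ s⁻¹)
    E ⇌ X, rate k3*(cs3 - [X]) while solid is left; crystals form when [X] > cs3 (cs3 = 0.082 M, k3 = 2.9 s⁻¹)

- the state of affairs at 20 min: stopped, and by what, or still going (it is still moving / all of Z has reacted / Q has run out first / forward and back rates have come level)
- how much of the Z has reacted by 20 min
- how much X there is at 20 min, in percent of the Z charged
- how much Z.Q there is at 20 min, in percent of the Z charged

- X is meant together with its E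
- solid, in amounts per volume of the solution: E
- the reaction counts as stopped when no species that holds the Z changes by six tenths of a point or more over the second half of the time
- run time (flask): 20 min

While crystals stand, [X] stays at 0.082 M. With both reversible steps level, the reacted Z, c, then obeys c = G[Z][Q], where G is the equilibrium constant for forming Z.Q times one plus the ratio of the other constant to the solubility. That makes 3.71 M⁻¹, which I named the crystal-held constant, an apparent equilibrium constant.

I took the settings in turn. For time I counted turnovers: the forward half-life of Z.Q is 0.58 min, longer than the 0.33 min of Z. The 20 min of this flask is far longer than the first of these and holds 34.5 of them, so I expected balance and no gain from more time. For the charges, c = G([Z] charged − c)([Q] charged − c) gave 0.411 M. That is a conversion of 41.1%, with X and its E together at 0.331 M, above the solubility, or 33.1% of the Z charged, and Z.Q at 7.99%. With the other charge held, a small factor on a charge moves c in proportion to that charge over what remains of it: 3.18 for Q, 1.70 for Z. I therefore ranked Q above Z.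

The forecast gave forward and back rates have come level, with conversion 41.1%, X 33.2% and Z.Q 8%, saying: “the reaction has stopped at equilibrium, not through Q running out”. Its X differs from mine in the last digit.

The simulation gave forward and back rates have come level, with conversion 41.1%, X 33.1% and Z.Q 7.99%. From the end amounts, c over [Z][Q] reads 3.71 M⁻¹. The settings ranked Q (7.5 points), then Z (5 points), then time (under 0.05 points), and the time allowed made no difference.

The step from Z.Q had half of its turnover up to 20 min behind it by 1.08 min, much earlier than that time. Z read 58.9% at 10.0 min and 58.9% at 200 min.

For the neighbour flask with 0.36 M of Q, the same G gives a conversion of 26.3%. The simulation of that flask gave 26.3%.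

(The rate constants are invented, and the outcome is calculated.)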